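The target is the entry I want, and I keep a ledger of the substrate, the limiting reagent for the two products taken together: each percent should close as target or as other capture product.

all flasks: substrate 0.050 M
- maple: second nucleophile 1.1 equiv; protic impurity 0.013 M; solid first nucleophile 0.50 equiv; run made earlier
- cedar: second nucleophile 1.1 equiv; protic impurity 0.019 M; solid first nucleophile 0.50 equiv; run made earlier
- alder: second nucleophile 1.7 equiv; protic impurity 0.025 M; solid first nucleophile 0.50 equiv; run made earlier
- flask: second nucleophile 1.10 equiv; protic impurity 0.0250 M; solid first nucleophile 0.500 equiv; time 8.0 d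

| run | time / d | target / % | other capture product / % | substrate / % |
|---|---|---|---|---|
| maple | 0.417 | 16 | 70 | 17 |
| maple | 0.625 | 18 | 76 | 5 |
| maple | 0.833 | 20 | 78 | 3 |
| maple | 1.25 | 21 | 81 | 0 |
| maple | 2.08 | 19 | 81 | 0 |
| maple | 3.00 | 21 | 80 | 0 |
| maple | 5.00 | 22 | 80 | 0 |
| cedar | 0.250 | 13 | 57 | 33 |
| cedar | 0.833 | 17 | 82 | 2 |
| cedar | 1.25 | 18 | 82 | 0 |
| cedar | 2.08 | 17 | 83 | 0 |
| cedar | 3.00 | 19 | 83 | 0 |
| cedar | 4.00 | 18 | 81 | 0 |
| cedar | 5.00 | 18 | 81 | 0 |
| alder | 0.417 | 11 | 76 | 15 |
| alder | 0.833 | 14 | 88 | 1 |
| alder | 1.25 | 10 | 87 | 1 |
| alder | 2.50 | 12 | 87 | 0 |
| alder | 5.00 | 10 | 88 | 2 |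

(scatter of a reading: 1.5 percentage points)

1. ratio of target to other capture product at 20 min
2. ratio of target to other capture product at 8.0 d
3. which of target and other capture product there is more of at 8.0 d

- at the start none of the solid first nucleophile is in solution

In the cedar run, the ledger closes by 1.25 d, with substrate at 0%, target at 18% and other capture product at 82%. I assume each unit of other capture product costs one unit of second nucleophile, so the dissolved first nucleophile competes against a shrinking rival. Let N be the second nucleophile left, in equivalents of substrate. I carry a capture constant a, a selectivity factor: target gained per other capture product gained, multiplied by N, which makes target equal a ln(N at start / N at end), and cedar gives 0.132. The alder run, with 1.7 equiv of second nucleophile and 0.025 M of protic impurity, gives 0.139 from its reading at 1.25 d, so a agrees within the scatter between these two runs, which differ in both charges.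

The flask has cedar's charge of second nucleophile and alder's impurity, so I keep cedar's a. Target then closes near 18.0%, which gives my late ratio of 0.220. At the early end the ratio starts from zero, since no first nucleophile is dissolved, and cedar reads 0.228 at 0.250 d. A straight join gives me 0.0127 at 20 min.

The forecast differs from me at both ends, printing 0.07 and 0.21, with other capture product ahead, and it reasons that “The target stays flat once the substrate is gone”.

The flask gives 0.0675 at 20 min and 0.204 at 8.0 d, with other capture product ahead, 83.0% against 17.0% of target.

    first nucleophile + intermediate → target (k = 560 /M/h)
    solid first nucleophile ⇌ first nucleophile, rate k2*(cs2 - [first nucleophile]) while solid is left; crystals form when [first nucleophile] > cs2 (solubility = 48.0 mM, k = 0.880 /h)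
    first nucleophile + protic impurity → quenched reagent (k = 4.60 /M/h)
    substrate → intermediate (k = 0.190 /h)
    second nucleophile + intermediate → other capture product (k = 1000 /M/h)

The closing entries of the flask give a = 0.121, and those of the neighbour flask with 0.300 equiv of solid first nucleophile, which closes at 10.9% target, give 0.0654. By its step alone, the substrate has a half-life of 0.15 d on its way to intermediate. The first nucleophile, with the impurity as charged, has a longer half-life of 0.25 d by the quench alone. The neighbour flask with 0.280 equiv of second nucleophile ends with target ahead at a ratio of 1.36, its second nucleophile at 0% and 33.8% of the substrate still intermediate.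

Readings and results are calculated with made-up constants, noise included.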